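**Plan**
Numbering: lactone O1, C2 (C=O), C3 (hydroxybutyl), C4 (Br), C5, exocyclic C6 (I). Cuts, in retrosynthetic order: O1–C5 (lactone closure), C6–I (iodoalkyne from silylalkyne), the C2 carboxyl (from a vinyl group), the C3–C2/C4–Br pair (anti addition across an alkyne), the carbinol C–H (ketone reduction), the acyl–alkynyl C–C bond.
Enabling feature: C5 with its exocyclic C6HI is the enol ester of an alkyne C5≡C6 held cis to the carboxyl on the C3=C4 alkene, and iodine cis to O1 is what anti addition of the carboxyl O–H across a 1-iodoalkyne delivers.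
Forward: the C8 diynol chain is built first, the tetrasubstituted C3=C4 alkene is then set by alkoxide-directed anti-vinylmagnesiation and bromination, the vinyl group is degraded to CO2H, and the only ring (the furanone) closes last.
Stereochemistry: the (R)-carbinol comes from catalyst-controlled Noyori transfer hydrogenation, the C3=C4 geometry from a five-membered magnesium chelate, and the (Z)-C5=C6 geometry from anti-oxyauration followed by stereoretentive protodeauration.

Key step: step 7

Remark: the (R,R)-configured ruthenium catalyst is chosen on the expectation that the alkynyl group takes the place that aryl takes in simple ketones; should the opposite sense be found, the (S,S) complex would be used.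

**Step 1**
Reactants: 1 1,4-bis(trimethylsilyl)buta-1,3-diyne; 2 butanoyl chloride
Product: 3 1-(trimethylsilyl)octa-1,3-diyn-5-one
Conditions: AlCl3 (1.1 equiv), CH2Cl2, 0 °C; cold aq HCl work-up
Reagents that add atoms: none
Why: Friedel–Crafts-type acylative ipso-desilylation, in which the acylium ion attacks one silylated alkyne terminus through a β-silyl-stabilised cation and the electron-poor ynone should resist a second acylation.

**Step 2**
Reactants: 3 1-(trimethylsilyl)octa-1,3-diyn-5-one
Product: 4 (5R)-1-(trimethylsilyl)octa-1,3-diyn-5-ol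
Conditions: Ru[(R,R)-TsDPEN](p-cymene) (preformed amido complex, 1 mol %), iPrOH, rt
Reagents that add atoms: none
Why: Noyori asymmetric transfer hydrogenation of an alkynyl ketone, in which the chiral ruthenium hydride differentiates the alkynyl and propyl flanks in a six-membered transition state and so should set the (R)-carbinol, while the base-free catalyst spares the C–Si bond.

**Step 3**
Reactants: 4 (5R)-1-(trimethylsilyl)octa-1,3-diyn-5-ol; 5 vinylmagnesium chloride
Product: 8 (3Z,4R)-3-[1-bromo-3-(trimethylsilyl)prop-2-yn-1-ylidene]hept-1-en-4-ol, via chloromagnesium alkoxide 6 (not isolated), via oxamagnesacycle 7 (not isolated)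
Conditions: 5 (4 equiv), THF, 0 °C to 50 °C; then NBS (4.5 equiv), −78 °C to −20 °C; aq NH4Cl
Reagents that add atoms: vinylmagnesium chloride 5, C=C[Mg]Cl; N-bromosuccinimide, O=C1CCC(=O)N1Br
Why: Alkoxide-directed anti-carbomagnesiation of a propargylic alcohol, in which vinyl adds to the alkyne carbon next to the carbinol and magnesium ends on the distal carbon inside a five-membered O–Mg chelate, so that stereoretentive bromination should place Br cis to the carbinol and vinyl cis to the silylalkyne.

**Step 4**
Reactants: 8 (3Z,4R)-3-[1-bromo-3-(trimethylsilyl)prop-2-yn-1-ylidene]hept-1-en-4-ol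
Product: 10 (2E)-3-bromo-2-[(1R)-1-hydroxybutyl]-5-(trimethylsilyl)pent-2-en-4-ynal, via vicinal diol 9 (not isolated)
Conditions: OsO4 (2 mol %), NaIO4 (4 equiv), 2,6-lutidine (2 equiv), 1,4-dioxane/H2O (3:1), rt
Reagents that add atoms: osmium tetroxide, O=[Os](=O)(=O)=O; sodium periodate, [Na+].[O-]I(=O)(=O)=O
Why: Lemieux–Johnson oxidative cleavage, in which OsO4 should dihydroxylate the terminal monosubstituted vinyl group much faster than the bromine-deactivated tetrasubstituted alkene or the alkynes, and periodate cleaves only the new 1,2-diol.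

**Step 5**
Reactants: 10 (2E)-3-bromo-2-[(1R)-1-hydroxybutyl]-5-(trimethylsilyl)pent-2-en-4-ynal
Product: 11 (2E)-3-bromo-2-[(1R)-1-hydroxybutyl]-5-iodopent-2-en-4-ynal
Conditions: NIS (1.2 equiv), AgNO3 (10 mol %), acetone, rt, dark
Reagents that add atoms: N-iodosuccinimide, O=C1CCC(=O)N1I
Why: Silver-catalysed iododesilylation of a silylalkyne through the silver acetylide is a standard entry to 1-iodoalkynes, and it is placed before the acid is unveiled so that no premature silver-triggered lactonisation can occur.

**Step 6**
Reactants: 11 (2E)-3-bromo-2-[(1R)-1-hydroxybutyl]-5-iodopent-2-en-4-ynal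
Product: 12 (2E)-3-bromo-2-[(1R)-1-hydroxybutyl]-5-iodopent-2-en-4-ynoic acid
Conditions: NaClO2, NaH2PO4, 2-methylbut-2-ene, t-BuOH/H2O, 0 °C to rt
Reagents that add atoms: sodium chlorite, [Na+].[O-]Cl=O
Why: Pinnick oxidation should convert the enal into the acid under buffered conditions, with 2-methylbut-2-ene scavenging HOCl so that the secondary carbinol, the vinyl bromide and the iodoalkyne survive.

**Step 7**
Reactants: 12 (2E)-3-bromo-2-[(1R)-1-hydroxybutyl]-5-iodopent-2-en-4-ynoic acid
Product: 14 (5Z)-4-bromo-3-[(1R)-1-hydroxybutyl]-5-(iodomethylidene)furan-2(5H)-one, via vinylgold lactone 13 (not isolated)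
Conditions: Ph3PAuNTf2 (3 mol %), CH2Cl2, rt, dark
Reagents that add atoms: none
Why: Cationic monovalent gold π-activates the iodoalkyne of 12, the carboxyl oxygen attacks the internal alkyne carbon C5 anti to the metal to give vinylgold lactone 13, and protodeauration by the released acid proton with retention at C6 should liberate 14 and the catalyst. The closest known reaction types are the gold- or mercury-catalysed cycloisomerisation of ω-haloalkynoic acids to (Z)-haloenol lactones, the silver- or gold-catalysed lactonisation of cis-enynoic acids to γ-ylidenebutenolides, and the gold-catalysed anti addition of carboxylic acids to 1-iodoalkynes. The furanone ring closes in the 5-exo-dig mode. No new stereocentre is formed; the C5=C6 geometry is controlled by anti addition of O and Au followed by stereoretentive C–Au protonolysis, which leaves iodine cis to O1 (Z), and the (R)-carbinol is not touched. The step needs 5-exo over 6-endo closure, which the iodine substituent should secure by polarising the gold–alkyne complex so that the nucleophile adds to the carbon remote from iodine. It also needs the carboxyl and not the carbinol oxygen to add, which the C3=C4 geometry fixed in step 3 secures by holding the carbinol cis to bromine and out of reach of the alkyne.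

**Compound list**
1 | 1,4-bis(trimethylsilyl)buta-1,3-diyne | C[Si](C)(C)C#CC#C[Si](C)(C)C | starting material
2 | butanoyl chloride | CCCC(Cl)=O | starting material
3 | 1-(trimethylsilyl)octa-1,3-diyn-5-one | CCCC(=O)C#CC#C[Si](C)(C)C | intermediate
4 | (5R)-1-(trimethylsilyl)octa-1,3-diyn-5-ol | CCC[C@@H](O)C#CC#C[Si](C)(C)C | intermediate
5 | vinylmagnesium chloride | C=C[Mg]Cl | starting material
6 | chloromagnesium alkoxide of 4 (not isolated) | CCC[C@@H](O[Mg]Cl)C#CC#C[Si](C)(C)C | intermediate
7 | oxamagnesacycle: five-membered O–Mg–C=C chelate carrying vinyl on the carbon next to the carbinol and the silylalkyne on the magnesiated carbon (not isolated) | CCC[C@H]1O[Mg]C(C#C[Si](C)(C)C)=C1C=C | intermediate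
8 | (3Z,4R)-3-[1-bromo-3-(trimethylsilyl)prop-2-yn-1-ylidene]hept-1-en-4-ol (Br cis to the carbinol carbon) | CCC[C@@H](O)/C(C=C)=C(\Br)C#C[Si](C)(C)C | intermediate
9 | (4R)-3-[1-bromo-3-(trimethylsilyl)prop-2-yn-1-ylidene]heptane-1,2,4-triol, Br cis to C4, both C2 epimers (not isolated) | CCC[C@@H](O)/C(C(O)CO)=C(\Br)C#C[Si](C)(C)C | intermediate
10 | (2E)-3-bromo-2-[(1R)-1-hydroxybutyl]-5-(trimethylsilyl)pent-2-en-4-ynal | CCC[C@@H](O)/C(C=O)=C(\Br)C#C[Si](C)(C)C | intermediate
11 | (2E)-3-bromo-2-[(1R)-1-hydroxybutyl]-5-iodopent-2-en-4-ynal | CCC[C@@H](O)/C(C=O)=C(\Br)C#CI | intermediate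
12 | (2E)-3-bromo-2-[(1R)-1-hydroxybutyl]-5-iodopent-2-en-4-ynoic acid (carboxyl cis to the iodoalkyne) | CCC[C@@H](O)/C(C(O)=O)=C(\Br)C#CI | intermediate
13 | vinylgold lactone: the furanone of 14 with Ph3PAu in place of H on C6, gold trans to O1 (not isolated) | CCC[C@@H](O)C1=C(Br)/C(=C(/I)[Au-][P+](c2ccccc2)(c2ccccc2)c2ccccc2)OC1=O | intermediate
14 | (5Z)-4-bromo-3-[(1R)-1-hydroxybutyl]-5-(iodomethylidene)furan-2(5H)-one | CCC[C@@H](O)C1=C(Br)/C(=C/I)OC1=O | target

**Count and risks**
Total steps: 7. Longest linear sequence: 7 steps.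

Step 3. Risk: the alkenylmagnesium centre is conjugated to the second alkyne, so the addition could lose site selectivity, or bromination could take place at the remote silylated terminus. Fallback, setting out from 2 and returning at 8: acylation of bis(trimethylsilyl)acetylene with 2 (AlCl3, CH2Cl2) should give 1-(trimethylsilyl)hex-1-yn-3-one F1. The transfer hydrogenation of step 2 should then give (3R)-1-(trimethylsilyl)hex-1-yn-3-ol F2. Anti-vinylmagnesiation and NBS quench on this mono-alkyne, where no second triple bond can interfere, should give (3Z,4R)-3-[bromo(trimethylsilyl)methylidene]hept-1-en-4-ol F3. Stereoretentive ipso-iododesilylation (NIS, hexafluoropropan-2-ol, 0 °C) should give (3E,4R)-3-[bromo(iodo)methylidene]hept-1-en-4-ol F4. Sonogashira coupling with ethynyltrimethylsilane (PdCl2(PPh3)2, CuI, Et3N, rt), in which zerovalent palladium should insert into C–I well before C–Br, should return 8.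

Step 7. Risk: competing 6-endo closure, 1,2-migration of iodine through a gold vinylidene, loss of iodine by metal–halogen exchange, or light-induced Z to E isomerisation. Fallback, setting out from 10 and returning at 14: Pinnick oxidation of 10 should give (2E)-3-bromo-2-[(1R)-1-hydroxybutyl]-5-(trimethylsilyl)pent-2-en-4-ynoic acid F5. Silver-catalysed 5-exo-dig lactonisation (Ag2CO3 cat., toluene, rt) should give (5Z)-4-bromo-3-[(1R)-1-hydroxybutyl]-5-[(trimethylsilyl)methylidene]furan-2(5H)-one F6. Ipso-iododesilylation (NIS, MeCN, 0 °C, dark), in which O1 stabilises the β-silyl cation at C5, should give 14 with iodine in the place of silicon.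

Step 4. Risk: osmylation of the wrong π-bond, over-oxidation, or E/Z scrambling of the β-bromo enal by addition–elimination under the aqueous conditions. Fallback, setting out from 4 and returning at 11: copper-catalysed anti-carbomagnesiation of 4 with (isopropoxydimethylsilyl)methylmagnesium chloride (CuI 10 mol %, THF) and NBS quench should give (3E,5R)-3-bromo-4-{[dimethyl(propan-2-yloxy)silyl]methyl}-1-(trimethylsilyl)oct-3-en-1-yn-5-ol F7. Tamao–Fleming oxidation (H2O2, KF, KHCO3, THF/MeOH), which should also cleave the alkynyl C–Si bond, should give (2Z)-3-bromo-2-[(1R)-1-hydroxybutyl]pent-2-en-4-yn-1-ol F8. Selective oxidation of the primary allylic alcohol (TEMPO, PhI(OAc)2, CH2Cl2) should give (2E)-3-bromo-2-[(1R)-1-hydroxybutyl]pent-2-en-4-ynal F9. Iodination of the terminal alkyne (NIS, AgNO3 cat., acetone) should return 11.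

**Further compounds**
F1 | step 3 | 1-(trimethylsilyl)hex-1-yn-3-one | CCCC(=O)C#C[Si](C)(C)C
F2 | step 3 | (3R)-1-(trimethylsilyl)hex-1-yn-3-ol | CCC[C@@H](O)C#C[Si](C)(C)C
F3 | step 3 | (3Z,4R)-3-[bromo(trimethylsilyl)methylidene]hept-1-en-4-ol | CCC[C@@H](O)/C(C=C)=C(\Br)[Si](C)(C)C
F4 | step 3 | (3E,4R)-3-[bromo(iodo)methylidene]hept-1-en-4-ol | CCC[C@@H](O)/C(C=C)=C(\Br)I
F5 | step 7 | (2E)-3-bromo-2-[(1R)-1-hydroxybutyl]-5-(trimethylsilyl)pent-2-en-4-ynoic acid | CCC[C@@H](O)/C(C(O)=O)=C(\Br)C#C[Si](C)(C)C
F6 | step 7 | (5Z)-4-bromo-3-[(1R)-1-hydroxybutyl]-5-[(trimethylsilyl)methylidene]furan-2(5H)-one | CCC[C@@H](O)C1=C(Br)/C(=C/[Si](C)(C)C)OC1=O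
F7 | step 4 | (3E,5R)-3-bromo-4-{[dimethyl(propan-2-yloxy)silyl]methyl}-1-(trimethylsilyl)oct-3-en-1-yn-5-ol | CCC[C@@H](O)/C(C[Si](C)(C)OC(C)C)=C(\Br)C#C[Si](C)(C)C
F8 | step 4 | (2Z)-3-bromo-2-[(1R)-1-hydroxybutyl]pent-2-en-4-yn-1-ol | CCC[C@@H](O)/C(CO)=C(\Br)C#C
F9 | step 4 | (2E)-3-bromo-2-[(1R)-1-hydroxybutyl]pent-2-en-4-ynal | CCC[C@@H](O)/C(C=O)=C(\Br)C#C
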